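**Retrosynthetic overview**
1. The target is a genkwanin unit (5,4'-dihydroxy-7-methoxyflavone) joined through C3' of its ring B to C3 of ring C of an apigenin unit. It is reached by global dealkylation of the tetrabenzyl isopropyl ether 14, with the 7-methoxy group carried from the start.
2. Key disconnection: the C3'–C3 inter-flavone bond and the O1–C2 bond of apigenin ring C are cut together. This gives aryl iodide 7 (the complete genkwanin unit) and the acyclic ynone 13; forward, a palladium-catalysed arylative, debenzylative 6-endo-dig cyclization.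
3. Enabling feature: in the apigenin unit, C3 and C2 of ring C are the alpha and beta carbons of the C2=C3–C4=O enone and C2 bears O1 of ring A, so ring C is the closed form of an aryl ynone. Ring A is 5,7-dioxygenated beside O1, so the ynone aryl ring is a mirror-symmetric 2,4,6-tris(benzyloxy)phenyl group and either ortho oxygen can become O1. C3' of genkwanin ring B lies ortho to O4' and is bought as an iodide.
4. Iodide 7 comes from a Claisen–Schmidt chalcone (acetophenone 2 plus aldehyde 4) and I2/DMSO closure of genkwanin ring C. Ynone 13 comes from acetylide addition to aldehyde 9 and MnO2 oxidation.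
5. Ring order: rings A and B of both units are bought; genkwanin ring C is closed first (step 4) and apigenin ring C last (step 8).

Key step: step 8

Remark: the target has no stereocenter and its C3–C3' axis is drawn without a descriptor, so the axis is treated as stereochemically undefined and no control of it is planned.

**Route**

Step 1
Reactants: 1 1-(2,6-dihydroxy-4-methoxyphenyl)ethan-1-one
Product: 2 1-[2-(benzyloxy)-6-hydroxy-4-methoxyphenyl]ethan-1-one
Conditions: BnBr (1.05 equiv), K2CO3, acetone, reflux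
Reagents that add atoms: benzyl bromide, BrCc1ccccc1
Why: Williamson ether synthesis; after the first benzylation the remaining phenol is hydrogen-bonded to the acetyl C=O and should react much more slowly, which leaves the phenol needed for closure of genkwanin ring C.

Step 2
Reactants: 3 4-hydroxy-3-iodobenzaldehyde
Product: 4 3-iodo-4-(propan-2-yloxy)benzaldehyde
Conditions: 2-bromopropane, K2CO3, DMF, 60 °C
Reagents that add atoms: 2-bromopropane, CC(C)Br
Why: Williamson ether synthesis; the isopropyl ether is chosen because it offers no arene C–H bond beside the later arylpalladium centre and is cleaved by BCl3 together with the benzyl ethers.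

Step 3
Reactants: 2 1-[2-(benzyloxy)-6-hydroxy-4-methoxyphenyl]ethan-1-one; 4 3-iodo-4-(propan-2-yloxy)benzaldehyde
Product: 5 (2E)-1-[2-(benzyloxy)-6-hydroxy-4-methoxyphenyl]-3-[3-iodo-4-(propan-2-yloxy)phenyl]prop-2-en-1-one
Conditions: KOH (50% aq.), EtOH, rt
Reagents that add atoms: none
Why: Claisen–Schmidt condensation (aldol addition, then E1cB dehydration) of the methyl ketone with the non-enolisable aldehyde, giving the conjugated E alkene as the thermodynamic isomer.

Step 4
Reactants: 5 (2E)-1-[2-(benzyloxy)-6-hydroxy-4-methoxyphenyl]-3-[3-iodo-4-(propan-2-yloxy)phenyl]prop-2-en-1-one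
Product: 7 5-(benzyloxy)-2-[3-iodo-4-(propan-2-yloxy)phenyl]-7-methoxy-4H-chromen-4-one, via racemic flavanone 6 (not isolated)
Conditions: I2 (10 mol%), DMSO, 130 °C
Reagents that add atoms: none
Why: Iodine-catalysed oxidative cyclization of a 2'-hydroxychalcone: 6-endo-trig oxa-Michael closure gives flavanone 6, which iodine dehydrogenates with DMSO as terminal oxidant; the C2 stereocenter of 6 forms without control and is erased, and the aryl iodide and the ethers should tolerate the conditions.

Step 5
Reactants: 8 2,4,6-trihydroxybenzaldehyde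
Product: 9 2,4,6-tris(benzyloxy)benzaldehyde
Conditions: BnBr (3.6 equiv), K2CO3, DMF, 70 °C
Reagents that add atoms: benzyl bromide, BrCc1ccccc1
Why: Threefold Williamson ether synthesis; the formyl group lowers the ring nucleophilicity so that O- rather than C-benzylation is expected, and excess reagent with heating should also alkylate the two hydrogen-bonded ortho phenols.

Step 6
Reactants: 10 1-(benzyloxy)-4-ethynylbenzene; 9 2,4,6-tris(benzyloxy)benzaldehyde
Product: 12 racemic 1-[2,4,6-tris(benzyloxy)phenyl]-3-[4-(benzyloxy)phenyl]prop-2-yn-1-ol, via lithium acetylide 11 (not isolated)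
Conditions: n-BuLi, THF, −78 °C; then 9, −78 to 0 °C; H2O
Reagents that add atoms: none
Why: Deprotonation of the terminal alkyne and 1,2-addition of the lithium acetylide to the aldehyde; the carbinol stereocenter forms without control (racemate) and is removed in step 7, and the acid-sensitive alcohol is carried on crude.

Step 7
Reactants: 12 racemic 1-[2,4,6-tris(benzyloxy)phenyl]-3-[4-(benzyloxy)phenyl]prop-2-yn-1-ol
Product: 13 1-[2,4,6-tris(benzyloxy)phenyl]-3-[4-(benzyloxy)phenyl]prop-2-yn-1-one
Conditions: MnO2 (activated, excess), CH2Cl2, rt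
Reagents that add atoms: none
Why: MnO2 oxidation of a benzylic propargylic alcohol to the conjugated ynone under neutral conditions that leave benzyl ethers and alkyne untouched.

Step 8
Reactants: 7 5-(benzyloxy)-2-[3-iodo-4-(propan-2-yloxy)phenyl]-7-methoxy-4H-chromen-4-one; 13 1-[2,4,6-tris(benzyloxy)phenyl]-3-[4-(benzyloxy)phenyl]prop-2-yn-1-one
Product: 14 5,7-bis(benzyloxy)-2-[4-(benzyloxy)phenyl]-3-{5-[5-(benzyloxy)-7-methoxy-4-oxo-4H-chromen-2-yl]-2-(propan-2-yloxy)phenyl}-4H-chromen-4-one
Conditions: Pd2(dba)3 (5 mol%), P(2-furyl)3 (20 mol%), KOAc (2 equiv), 13 (1.2 equiv), DMF, 90 °C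
Reagents that add atoms: none
Why: Proposed new method: oxidative addition of the C–I bond of 7 to zerovalent palladium gives an arylpalladium species that binds the alkyne of 13, one of the two equivalent ortho benzyloxy oxygens of ring A attacks the carbonyl-polarised beta carbon anti to the metal (6-endo-dig closure of ring C of the apigenin unit), acetate takes the benzyl group from the resulting oxonium ion as benzyl acetate, and C–C reductive elimination at divalent palladium joins C3 to C3' and returns the catalyst. The closest known reaction types are the ICl-induced dealkylative 6-endo-dig cyclization of ortho-alkoxyaryl ynones to 3-iodochromones, the oxypalladation/reductive elimination of ortho-alkynylphenols with aryl halides to 2,3-disubstituted benzofurans, the palladium-catalysed cyclization/arylation of tert-butylimines of ortho-alkynylbenzaldehydes (neutral nucleophile, alkyl group lost) and the PtCl2-catalysed carboalkoxylation of ortho-alkynylphenyl benzyl ethers; new here is an arylpalladium electrophile acting on an ortho-benzyloxyaryl ynone. No stereocenter is formed. The step needs anti-oxypalladation to outrun syn-carbopalladation of the alkyne, shift of the benzyl cation to C3 and protodepalladation: the ynone polarisation directs oxygen to the beta carbon, the mirror symmetry of ring A removes any choice between the ortho oxygens, the weakly donating P(2-furyl)3 keeps the metal electrophilic, excess acetate intercepts the benzyl group and the medium holds no proton source. An ether and not a free phenol is used as the nucleophile because an ortho-hydroxyaryl ynone would close to the 3-unsubstituted flavone with base alone, and the isopropyl ether beside the iodide of 7 offers no arene C–H bond for intramolecular direct arylation.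

Step 9
Reactants: 14 5,7-bis(benzyloxy)-2-[4-(benzyloxy)phenyl]-3-{5-[5-(benzyloxy)-7-methoxy-4-oxo-4H-chromen-2-yl]-2-(propan-2-yloxy)phenyl}-4H-chromen-4-one
Product: 15 5,7-dihydroxy-3-[2-hydroxy-5-(5-hydroxy-7-methoxy-4-oxo-4H-chromen-2-yl)phenyl]-2-(4-hydroxyphenyl)-4H-chromen-4-one
Conditions: BCl3 (12 equiv), pentamethylbenzene (10 equiv), CH2Cl2, −78 to 0 °C; then H2O/MeOH
Reagents that add atoms: none
Why: Lewis acid dealkylation of aryl ethers: BCl3 should cleave the four benzyl ethers at low temperature (benzyl cations trapped by pentamethylbenzene) and the isopropyl ether on warming, while the non-chelated 7-methoxy group should survive and aqueous work-up sets the phenols free.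

**Compound list**
1 | 1-(2,6-dihydroxy-4-methoxyphenyl)ethan-1-one | CC(=O)c1c(O)cc(OC)cc1O | starting material
2 | 1-[2-(benzyloxy)-6-hydroxy-4-methoxyphenyl]ethan-1-one | CC(=O)c1c(O)cc(OC)cc1OCc1ccccc1 | intermediate
3 | 4-hydroxy-3-iodobenzaldehyde | O=Cc1ccc(O)c(I)c1 | starting material
4 | 3-iodo-4-(propan-2-yloxy)benzaldehyde | CC(C)Oc1ccc(C=O)cc1I | intermediate
5 | (2E)-1-[2-(benzyloxy)-6-hydroxy-4-methoxyphenyl]-3-[3-iodo-4-(propan-2-yloxy)phenyl]prop-2-en-1-one | COc1cc(O)c(C(=O)/C=C/c2ccc(OC(C)C)c(I)c2)c(OCc2ccccc2)c1 | intermediate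
6 | racemic 5-(benzyloxy)-2-[3-iodo-4-(propan-2-yloxy)phenyl]-7-methoxy-2,3-dihydro-4H-chromen-4-one | COc1cc(OCc2ccccc2)c2C(=O)CC(c3ccc(OC(C)C)c(I)c3)Oc2c1 | intermediate (not isolated)
7 | 5-(benzyloxy)-2-[3-iodo-4-(propan-2-yloxy)phenyl]-7-methoxy-4H-chromen-4-one | COc1cc(OCc2ccccc2)c2c(=O)cc(-c3ccc(OC(C)C)c(I)c3)oc2c1 | intermediate
8 | 2,4,6-trihydroxybenzaldehyde | O=Cc1c(O)cc(O)cc1O | starting material
9 | 2,4,6-tris(benzyloxy)benzaldehyde | O=Cc1c(OCc2ccccc2)cc(OCc2ccccc2)cc1OCc1ccccc1 | intermediate
10 | 1-(benzyloxy)-4-ethynylbenzene | C#Cc1ccc(OCc2ccccc2)cc1 | starting material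
11 | lithium [4-(benzyloxy)phenyl]ethynide | [Li]C#Cc1ccc(OCc2ccccc2)cc1 | intermediate (not isolated)
12 | racemic 1-[2,4,6-tris(benzyloxy)phenyl]-3-[4-(benzyloxy)phenyl]prop-2-yn-1-ol | OC(C#Cc1ccc(OCc2ccccc2)cc1)c1c(OCc2ccccc2)cc(OCc2ccccc2)cc1OCc1ccccc1 | intermediate
13 | 1-[2,4,6-tris(benzyloxy)phenyl]-3-[4-(benzyloxy)phenyl]prop-2-yn-1-one | O=C(C#Cc1ccc(OCc2ccccc2)cc1)c1c(OCc2ccccc2)cc(OCc2ccccc2)cc1OCc1ccccc1 | intermediate
14 | 5,7-bis(benzyloxy)-2-[4-(benzyloxy)phenyl]-3-{5-[5-(benzyloxy)-7-methoxy-4-oxo-4H-chromen-2-yl]-2-(propan-2-yloxy)phenyl}-4H-chromen-4-one | COc1cc(OCc2ccccc2)c2c(=O)cc(-c3ccc(OC(C)C)c(-c4c(-c5ccc(OCc6ccccc6)cc5)oc5cc(OCc6ccccc6)cc(OCc6ccccc6)c5c4=O)c3)oc2c1 | intermediate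
15 | 5,7-dihydroxy-3-[2-hydroxy-5-(5-hydroxy-7-methoxy-4-oxo-4H-chromen-2-yl)phenyl]-2-(4-hydroxyphenyl)-4H-chromen-4-one | COc1cc(O)c2c(=O)cc(-c3ccc(O)c(-c4c(-c5ccc(O)cc5)oc5cc(O)cc(O)c5c4=O)c3)oc2c1 | target

**Step count and risks**
Total steps: 9. Longest linear sequence: 5 steps (steps 1, 3, 4, 8, 9, or steps 5, 6, 7, 8, 9).

Steps most likely to fail:

1. Step 8 (proposed new method). The ether oxygen may be too weak a nucleophile toward the palladium-bound alkyne, so that syn-carbopalladation of the ynone, benzyl transfer to C3 or reduction of the aryl iodide takes over. Fallback with known chemistry: setting out from 13, ICl in CH2Cl2 at −78 °C should give, by iododebenzylative 6-endo-dig cyclization, 5,7-bis(benzyloxy)-2-[4-(benzyloxy)phenyl]-3-iodo-4H-chromen-4-one F1. In parallel, 7 is converted by Miyaura borylation (B2pin2, PdCl2(dppf), KOAc, dioxane, 85 °C) into the pinacol boronate 5-(benzyloxy)-7-methoxy-2-[4-(propan-2-yloxy)-3-(4,4,5,5-tetramethyl-1,3,2-dioxaborolan-2-yl)phenyl]-4H-chromen-4-one F2. Suzuki–Miyaura coupling of F1 with F2 (Pd(PPh3)4, K3PO4, dioxane/H2O, 90 °C) forms the same C3–C3' bond and returns to the route at 14.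

2. Step 9. The 7-methyl ether may be cleaved during the warming needed for the isopropyl group, or benzyl cations may alkylate the electron-rich rings despite the scavenger. Fallback: setting out from 14, hydrogenolysis (H2, 10% Pd/C, THF/MeOH, rt) removes the four benzyl ethers and should give 5,7-dihydroxy-3-[5-(5-hydroxy-7-methoxy-4-oxo-4H-chromen-2-yl)-2-(propan-2-yloxy)phenyl]-2-(4-hydroxyphenyl)-4H-chromen-4-one F3. The isopropyl ether alone is then cleaved with AlCl3 in CH2Cl2 at rt, returning at 15.

3. Step 4. HI formed at 130 °C may strip the peri benzyl ether, or the oxidation may stall at the flavanone stage. Fallback by the Baker–Venkataraman route, setting out from 4 and 2: Pinnick oxidation of 4 (NaClO2, NaH2PO4, 2-methyl-2-butene, t-BuOH/H2O) gives 3-iodo-4-(propan-2-yloxy)benzoic acid F4. Steglich esterification of F4 with phenol 2 (EDC·HCl, DMAP, CH2Cl2) gives 2-acetyl-3-(benzyloxy)-5-methoxyphenyl 3-iodo-4-(propan-2-yloxy)benzoate F5. KOH in pyridine at 50 °C induces the O-to-C acyl shift to 1-[2-(benzyloxy)-6-hydroxy-4-methoxyphenyl]-3-[3-iodo-4-(propan-2-yloxy)phenyl]propane-1,3-dione F6. Cyclodehydration of F6 (cat. p-TsOH, toluene, reflux) returns at 7.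

**Further compounds**
F1 | step 8 | 5,7-bis(benzyloxy)-2-[4-(benzyloxy)phenyl]-3-iodo-4H-chromen-4-one | O=c1c(I)c(-c2ccc(OCc3ccccc3)cc2)oc2cc(OCc3ccccc3)cc(OCc3ccccc3)c12
F2 | step 8 | 5-(benzyloxy)-7-methoxy-2-[4-(propan-2-yloxy)-3-(4,4,5,5-tetramethyl-1,3,2-dioxaborolan-2-yl)phenyl]-4H-chromen-4-one | COc1cc(OCc2ccccc2)c2c(=O)cc(-c3ccc(OC(C)C)c(B4OC(C)(C)C(C)(C)O4)c3)oc2c1
F3 | step 9 | 5,7-dihydroxy-3-[5-(5-hydroxy-7-methoxy-4-oxo-4H-chromen-2-yl)-2-(propan-2-yloxy)phenyl]-2-(4-hydroxyphenyl)-4H-chromen-4-one | COc1cc(O)c2c(=O)cc(-c3ccc(OC(C)C)c(-c4c(-c5ccc(O)cc5)oc5cc(O)cc(O)c5c4=O)c3)oc2c1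
F4 | step 4 | 3-iodo-4-(propan-2-yloxy)benzoic acid | CC(C)Oc1ccc(C(=O)O)cc1I
F5 | step 4 | 2-acetyl-3-(benzyloxy)-5-methoxyphenyl 3-iodo-4-(propan-2-yloxy)benzoate | CC(=O)c1c(OC(=O)c2ccc(OC(C)C)c(I)c2)cc(OC)cc1OCc1ccccc1
F6 | step 4 | 1-[2-(benzyloxy)-6-hydroxy-4-methoxyphenyl]-3-[3-iodo-4-(propan-2-yloxy)phenyl]propane-1,3-dione | COc1cc(O)c(C(=O)CC(=O)c2ccc(OC(C)C)c(I)c2)c(OCc2ccccc2)c1
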